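## Structural features

The target joins three units: a coumarin (a benzene ring fused to a pyranone ring) is linked through its 7-oxygen and a methylene carbon C7 to C1 of a 2,6,6-trimethylcyclohex-2-ene carbocycle, whose C5 carries an isovalerate ester. The carbocycle (C1 CH–C7, C2 C–CH3, C3 =CH, C4 CH2, C5 CH–O, C6 CMe2) holds two stereocentres, C1 (S) and C5 (R); they are not adjacent but both flank the quaternary C6, and the C7 arm and the C5 oxygen are cis. Several groups are fragile. The pyranone lactone does not survive hydride or alkoxide. The C2=C3 alkene lies β,γ to C7, so C1 can epimerise and the alkene can slide into conjugation whenever C7 is a carbonyl. A C5 alkoxide beside a C1 ketone can undergo retro-aldol cleavage of C5–C6, and the δ-hydroxy enone can lose water in a vinylogous sense across C4–C5. The real difficulty is the C1–C6–C5 array, in which a quaternary carbon separates two stereocentres with no neighbouring group to relay configuration, together with the need to place the alkene at C2=C3 and not at C1=C2. The key step exploits the fact that C5 is a carbinol carbon bonded to quaternary C6 and, through C4, to the γ-position of a C1(=O)–C2(CH3)=C3 enone. Cutting C4–C5 therefore leaves an acyclic keto aldehyde whose only enolisable position is the γ-methyl C4, and a vinylogous aldol closes the carbocycle, sets C5 and leaves C2=C3 in place. The cis-1,3 relationship is used a second time: C7 on C1 and the oxygen on C5 can be tied into a bridged γ-lactone that forms only from the cis isomer, which relays C5 to C1. The keto aldehyde is cyclised as its (E)-silyl dienol ether and not as a metal dienolate, because the C1=C2 geometry of the nucleophile decides whether C4 can reach C5 and because a metal aldolate could revert or dehydrate.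

## Logic of the disconnections

20 to 18 and 19. The acyl–oxygen bond of the C5 ester is cut first, because the ester would not survive the hydride and alkoxide chemistry needed earlier. This removes a five-carbon side chain and leaves one free secondary hydroxyl. The forward step must acylate a hindered hydroxyl next to C6 without opening the pyranone.

18 to 16 and 17. The C7–O(aryl) bond is cut so that the pyranone-bearing aromatic unit enters after all reductions. The carbocyclic part becomes a small diol and the aromatic part a purchased phenol. The forward step must activate the primary C7 hydroxyl in preference to the C5 hydroxyl and let the phenoxide outrun internal ether formation.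

16 to 15. The two hydroxyls are reconnected through a C7 carbonyl (O5–C7 bond). A bridged lactone can exist only with C1 and C5 cis, so the relative configuration becomes a consequence of ring constraint. The forward hydride reduction must not epimerise C1.

15 to 13 (through 14). The lactone C7–O5 bond is cut and the alkene is moved from C2=C3 to C1=C2, which erases the C1 stereocentre. One stereocentre and a plain conjugated ester remain. The forward step needs reversible removal of C3–H, reprotonation at C1 and ring closure from the cis epimer only.

13 to 11 (through 12). The C1–C7 bond and the O–Si bond are cut; C7 is traced to a one-carbon gas and an alcohol, C1 to a vinyl sulfonate. The substrate simplifies to an enol derivative of a ketone. The forward step needs insertion at a tetrasubstituted vinyl carbon flanked by C6 and the C2 methyl.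

11 to 9 (through 10). The O–S bond is cut and the C3–H bond removed, which returns the C2=C3 unsaturation of a conjugated enone. This is the functionality the ring-forming step delivers. The forward step needs 1,4- rather than 1,2-hydride delivery and O-sulfonylation of a hindered enolate.

9 to 8. The O–Si bond is cut; the group is protective only. The forward silylation must avoid alkoxide formation, which would open the way to retro-aldol cleavage.

8 to 6 (through 7). The C4–C5 bond is cut. The ring opens to an achiral chain in which C5 is an aldehyde and C4 the γ-terminus of a silyl dienol ether. One ring, one skeletal bond and one stereocentre are removed. The forward step needs enantiofacial control at C5 from an external chiral activator; γ-selectivity follows from ring size.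

6 to 5. The O–Si bond is cut. The forward enol silylation must give the geometry with C6 and C3 cis on C1=C2 and must leave the aldehyde untouched.

5 to 2 and 3 (through 4). The C1–C6 bond between the ketone carbon and the quaternary carbon is cut, giving a four-carbon enamine and a five-carbon acid chloride. The forward step needs C-acylation of a β,β-disubstituted enamine without conjugate addition.

2 to 1. The C–N bond is cut, leaving a purchased aldehyde. The forward condensation needs removal of water only.

## Other disconnections considered

Alternative 1: The cut is made at the C5–O and O–C7 bonds of the bridged lactone 15, which are traced to oxygen insertion into the four-membered ketone of a pinane. The carbocycle, C6 with its two methyls and both stereocentres (the two bridgeheads) would then come ready-made from the terpene pool.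
- Forward key step: Baeyer–Villiger oxidation of 2,3-epoxychrysanthenone A1 with a buffered peracid to give epoxy lactone A2. Bridgehead C5 should migrate in preference to C1, because C1 is attached to the electron-poor epoxide carbon C2. Deoxygenation of the epoxide of A2 would give 15, after which steps 9 to 11 apply unchanged.
- In its favour: the cis relationship is built into a bicycle and cannot be lost, the absolute configuration is bought and not made, every reaction type is established, and the count from a commercial pinane enone to 20 would be about seven steps.
- Against it here: A1 has to be reached through a photochemical 1,3-acyl shift, which passes through ring-opened ketene species and can erode the bridgehead configuration. The migratory preference rests only on an inductive difference between two secondary bridgeheads. An epoxide beside a strained ring under peracid conditions invites cationic skeletal rearrangement. The C2=C3 alkene must be regenerated from the epoxide in the presence of the lactone.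
- Comparison: on structure the two plans are equal, since both pass through 15 and both fix C1 against C5 by the same lactone. On mechanism the alternative is the better, because it needs no unprecedented step and no catalyst-controlled enantioselection; the chosen plan can reach either antipode from achiral feedstock but at the price of an untested cyclisation. On step economy the alternative is the better by roughly four steps, provided the photochemical step and the deoxygenation need no extra operations.

Alternative 2: Two bonds are cut without opening the ring, C6–CH3 and C1–C7, which leads back to the six-membered enone A3 ((R)-4-silyloxy-3-methylcyclohex-2-enone) and two one-carbon reagents.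
- Forward key step: a chlorosilane-accelerated methylcuprate conjugate addition creates the quaternary C6 of A3, and the silyl enol ether so formed is hydroxymethylated at C1 in water under Yb(OTf)3 catalysis to give A4.
- In its favour: C6 is not stereogenic, so the conjugate addition carries no stereochemical risk. C1 in A4 lies α to a ketone and the cis (diequatorial) isomer is the thermodynamic one, a control element equal in kind to the lactone relay of the chosen plan. C7 arrives at the alcohol oxidation level, which saves the hydride step and is better in redox economy. All reactions are of established types.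
- Against it here: the ring and the C5 stereocentre are presupposed, so A3 needs its own asymmetric preparation. Cuprate addition to a fully substituted β-carbon beside a γ-silyloxy group is slow and open to γ-elimination. The ketone of A4 must still be converted into the C2 methyl and the C2=C3 alkene by regioselective enol sulfonate formation toward C3 and methyl cross-coupling, while the β-oxygenated C7 arm is prone to β-elimination.
- Comparison: on structure the chosen plan simplifies more, since it builds the ring from two small acyclic pieces whereas the alternative only decorates a ring. On mechanism the alternative is the better in certainty, but it leaves the absolute configuration to an earlier, separate problem. On step economy the two are about equal once the preparation of A3 is counted.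

Alternative 3: The ring is cut at C1–C6 and C4–C5, a Diels–Alder retron with C2=C3 as the new alkene, giving dienyl ether A5 (from 17 by one O-alkylation) and alkenylborolane A6.
- Forward key step: [4+2] cycloaddition of A5 with A6 (enantiomer chosen to set C1 and C5 as in 20) to cycloadduct A7, with boron ending on C5. Oxidation of the C–B bond with retention and acylation with 19 would complete 20.
- In its favour: ring, aryl ether and both stereocentres would be set in one step, and the pyranone never meets a hydride. The orientation wanted (boron para to the C2 methyl, meta to the C1 substituent) agrees with the usual bias of alkenylboranes, and an endo boron gives the cis product. Four to five steps in all is clearly better than the chosen plan in step economy and convergence.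
- Against it here: A6 is a β,β-disubstituted alkenylborane, a poor dienophile, and the C1–C6 bond must join a substituted diene terminus to a carbon that becomes quaternary. Facial control by a C2-symmetric borolane in a cycloaddition has no close precedent. The dialkylborane is a Lewis acid toward the pyranone carbonyl, and the C–B oxidation must avoid alkaline peroxide.
- Comparison: on structure the alternative is the better, since it disconnects two ring bonds at once and needs no relay of stereochemistry. On mechanism it is the equal of the chosen plan in being unprecedented at its key step, but weaker in that regiochemistry, relative and absolute configuration all depend on that one step; the chosen plan asks its new step for a single stereocentre and relays the second by a thermodynamic ring closure. On step economy the alternative is the better by about six steps if the cycloaddition proceeds.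

Key step: step 4

Remark on the chemistry: the (R,R) antipode of the bisphosphoramide is assumed to deliver C4 to the Re face of the C5 aldehyde; if the ring-closing case shows the opposite sense, the (S,S) antipode is used with no other change.

## Route

Step 1
Reactants: 1 isobutyraldehyde
Product: 2 N-(2-methylprop-1-en-1-yl)pyrrolidine
Conditions: pyrrolidine (1.1 equiv), cyclohexane, reflux, azeotropic removal of H2O; distillation
Reagents that add atoms: pyrrolidine, C1CCNC1
Why: Enamine formation by condensation of an α-branched aldehyde with a secondary amine; only one regioisomer is possible and no stereocentre is formed.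

Step 2
Reactants: 2 N-(2-methylprop-1-en-1-yl)pyrrolidine; 3 tigloyl chloride
Product: 5 (E)-2,2,4-trimethyl-3-oxohex-4-enal, via iminium chloride 4 (not isolated)
Conditions: Et2O, 0 °C → rt; then 1 M aq. HCl, 0 °C → rt
Reagents that add atoms: water, O
Why: Stork enamine acylation: the enamine β-carbon attacks the acid chloride to give C-acyl iminium salt 4, which cannot tautomerise because C6 is quaternary and so consumes no second equivalent of enamine; dilute acid hydrolyses it to the keto aldehyde with the (E) alkene untouched. No tertiary amine is added, so the acid chloride is not converted into a vinylketene.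

Step 3
Reactants: 5 (E)-2,2,4-trimethyl-3-oxohex-4-enal
Product: 6 (3E)-3-[(tert-butyldimethylsilyl)oxy]-2,2,4-trimethylhexa-3,5-dienal
Conditions: TBSOTf (1.2 equiv), Et3N (2.5 equiv), Et2O, −78 → 0 °C; pentane, cold aq. NaHCO3, filtration through basic alumina
Reagents that add atoms: tert-butyldimethylsilyl trifluoromethanesulfonate, CC(C)(C)[Si](C)(C)OS(=O)(=O)C(F)(F)F
Why: Soft enolisation: O-silylation of the only enolisable carbonyl and removal of a γ-proton from C4 give the 2-silyloxy diene. The (3E) geometry (C6 cis to C3) is expected because it keeps the quaternary C6 away from the C2 methyl, and excess amine in ether keeps the silyl triflate from activating the non-enolisable aldehyde.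

Step 4
Reactants: 6 (3E)-3-[(tert-butyldimethylsilyl)oxy]-2,2,4-trimethylhexa-3,5-dienal
Product: 8 (R)-5-hydroxy-2,6,6-trimethylcyclohex-2-en-1-one, via trichlorosilyl ether 7 (not isolated)
Conditions: SiCl4 (1.1 equiv), (R,R)-bisphosphoramide (two N,N′-dimethyl-1,1′-binaphthyl-2,2′-diamine phosphoramide units joined by an N,N′-dimethylpentane-1,5-diamine tether, 5 mol%), i-Pr2NEt (10 mol%), CH2Cl2 (0.05 M), −78 °C; then sat. aq. NaHCO3, 0 °C
Reagents that add atoms: none
Why: Proposed new method: the bisphosphoramide binds SiCl4 and expels chloride to give a chiral cationic trichlorosilyl species that activates the C5 aldehyde, the γ-terminus C4 of the silyl dienol ether attacks it, chloride removes the silyl group as TBSCl and the aldolate stays as trichlorosilyl ether 7 until hydrolysis; the closest known reaction types are the intermolecular Lewis-base-activated SiCl4 vinylogous Mukaiyama aldol addition of silyl dienol ethers to aldehydes and the racemic Lewis-acid-mediated intramolecular vinylogous Mukaiyama aldol, the catalytic enantioselective ring-closing version on an α-quaternary aliphatic aldehyde being the untested combination. The single ring (the carbocycle C1–C6) closes in a 6-(enolendo)-exo-trig mode, C1=C2 and C3=C4 of the nucleophile lying inside the forming ring and the C5=O bond outside it. The one new stereocentre, C5, is set by the catalyst alone, the substrate being achiral: attack of C4 on the Re face of the aldehyde gives (R). γ-Selectivity is needed and is secured by ring size, since attack through C2 would close a cyclobutane. The (3E) geometry of 6 is needed because only with C6 and C3 cis on C1=C2 can C4 reach C5, and the new C2=C3 alkene is then necessarily cis within the ring. A racemic background is not expected because SiCl4 without the Lewis base does not activate aldehydes. The non-basic medium and the silylated aldolate exclude retro-aldol cleavage of C5–C6 and vinylogous loss of water across C4–C5, while loss of water toward C6 is impossible and the aldehyde cannot enolise.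

Step 5
Reactants: 8 (R)-5-hydroxy-2,6,6-trimethylcyclohex-2-en-1-one
Product: 9 (R)-2,6,6-trimethyl-5-[(triethylsilyl)oxy]cyclohex-2-en-1-one
Conditions: Et3SiCl (1.3 equiv), imidazole (2.5 equiv), DMF, 0 °C → rt
Reagents that add atoms: chlorotriethylsilane, CC[Si](Cl)(CC)CC
Why: Silyl ether formation under imidazole catalysis, with no alkoxide formed, so retro-aldol cleavage and vinylogous dehydration of the β-hydroxy ketone are avoided; the triethylsilyl group is chosen because dilute acid removes it later, and C5 is untouched.

Step 6
Reactants: 9 (R)-2,6,6-trimethyl-5-[(triethylsilyl)oxy]cyclohex-2-en-1-one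
Product: 11 (R)-2,6,6-trimethyl-5-[(triethylsilyl)oxy]cyclohex-1-en-1-yl trifluoromethanesulfonate, via lithium enolate 10 (not isolated)
Conditions: LiBH(s-Bu)3 (1.1 equiv), THF, −78 °C; then PhNTf2 (1.2 equiv), −78 °C → rt; aq. NH4Cl
Reagents that add atoms: N-phenylbis(trifluoromethanesulfonimide), O=S(=O)(N(c1ccccc1)S(=O)(=O)C(F)(F)F)C(F)(F)F
Why: Reductive enol triflation: the bulky borohydride adds 1,4 because the carbonyl is shielded by C6 and the β-carbon C3 carries only hydrogen, giving the C1–C2 enolate regiospecifically, which is O-sulfonylated by the triflimide. C5 is not affected.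

Step 7
Reactants: 11 (R)-2,6,6-trimethyl-5-[(triethylsilyl)oxy]cyclohex-1-en-1-yl trifluoromethanesulfonate
Product: 13 methyl (R)-5-hydroxy-2,6,6-trimethylcyclohex-1-ene-1-carboxylate, via silyl ether ester 12 (not isolated)
Conditions: Pd(OAc)2 (5 mol%), 1,3-bis(diphenylphosphino)propane (5 mol%), CO (1 atm), Et3N (2 equiv), MeOH–DMF, 70 °C; then 1 M aq. HCl, MeOH, rt
Reagents that add atoms: carbon monoxide, [C-]#[O+]; methanol, CO
Why: Palladium-catalysed alkoxycarbonylation of an enol triflate: oxidative addition to zerovalent palladium formed in the flask, CO insertion and methanolysis of the acylpalladium place C7 on C1, the chelating phosphine supporting the hindered vinylpalladium. Dilute acid then cleaves the triethylsilyl ether without touching the twisted enoate.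

Step 8
Reactants: 13 methyl (R)-5-hydroxy-2,6,6-trimethylcyclohex-1-ene-1-carboxylate
Product: 15 (1S,5R)-2,8,8-trimethyl-6-oxabicyclo[3.2.1]oct-2-en-7-one, via cis hydroxy ester 14 (not isolated)
Conditions: KOt-Bu (1.5 equiv), THF, 0 °C → rt; then AcOH
Reagents that add atoms: none
Why: Base-mediated deconjugation with dynamic epimerisation–lactonisation: tert-butoxide reversibly removes the ring C3–H, α-protonation at C1 gives the 2-ene esters, and only the cis epimer 14 can bring its C5 alkoxide onto the ester across C6, helped by the gem-dimethyl effect. Lactone 15 cannot enolise at its bridgehead, so it is a sink that fixes C1 as S relative to C5 R, while the trans epimer returns through the dienolate.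

Step 9
Reactants: 15 (1S,5R)-2,8,8-trimethyl-6-oxabicyclo[3.2.1]oct-2-en-7-one
Product: 16 (1R,5S)-5-(hydroxymethyl)-4,6,6-trimethylcyclohex-3-en-1-ol
Conditions: LiAlH4 (1.5 equiv), THF, 0 °C → rt; H2O, 15% aq. NaOH, H2O
Reagents that add atoms: none
Why: Hydride reduction of a lactone to the diol; the intermediate lactol aluminate is reduced faster than it can enolise, so C1 keeps its configuration, and the isolated trisubstituted alkene is inert.

Step 10
Reactants: 16 (1R,5S)-5-(hydroxymethyl)-4,6,6-trimethylcyclohex-3-en-1-ol; 17 umbelliferone
Product: 18 7-{[(1S,5R)-5-hydroxy-2,6,6-trimethylcyclohex-2-en-1-yl]methoxy}-2H-chromen-2-one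
Conditions: 17 (1.5 equiv), PPh3 (1.5 equiv), diisopropyl azodicarboxylate (1.5 equiv), THF (0.5 M), 0 °C → rt
Reagents that add atoms: none
Why: Mitsunobu etherification: the acidic phenol 17 protonates the phosphine–azodicarboxylate betaine, the primary C7 hydroxyl is activated in preference to the hindered C5 hydroxyl and is displaced by the phenoxide in an SN2 step at a non-stereogenic carbon. The neutral medium spares the pyranone.

Step 11
Reactants: 18 7-{[(1S,5R)-5-hydroxy-2,6,6-trimethylcyclohex-2-en-1-yl]methoxy}-2H-chromen-2-one; 19 isovaleryl chloride
Product: 20 (1R,5S)-4,6,6-trimethyl-5-{[(2-oxo-2H-chromen-7-yl)oxy]methyl}cyclohex-3-en-1-yl 3-methylbutanoate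
Conditions: 19 (1.5 equiv), pyridine (3 equiv), 4-(dimethylamino)pyridine (0.1 equiv), CH2Cl2, 0 °C → rt
Reagents that add atoms: none
Why: Acylation of a hindered secondary alcohol by an acid chloride under nucleophilic catalysis; pyridine buffers the HCl, the pyranone and aryl ether are stable, and neither stereocentre is touched.

## Compound list

1 | isobutyraldehyde (2-methylpropanal) | CC(C)C=O | starting material
2 | N-(2-methylprop-1-en-1-yl)pyrrolidine | CC(C)=CN1CCCC1 | intermediate
3 | tigloyl chloride, (E)-2-methylbut-2-enoyl chloride | C/C=C(\C)C(Cl)=O | starting material
4 | 1-[(4E)-2,2,4-trimethyl-3-oxohex-4-en-1-ylidene]pyrrolidin-1-ium chloride; not isolated | C/C=C(\C)C(=O)C(C)(C)C=[N+]1CCCC1.[Cl-] | intermediate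
5 | (E)-2,2,4-trimethyl-3-oxohex-4-enal | C/C=C(\C)C(=O)C(C)(C)C=O | intermediate
6 | (3E)-3-[(tert-butyldimethylsilyl)oxy]-2,2,4-trimethylhexa-3,5-dienal | C=C/C(C)=C(/O[Si](C)(C)C(C)(C)C)C(C)(C)C=O | intermediate
7 | (R)-2,6,6-trimethyl-5-[(trichlorosilyl)oxy]cyclohex-2-en-1-one; not isolated | CC1=CC[C@@H](O[Si](Cl)(Cl)Cl)C(C)(C)C1=O | intermediate
8 | (R)-5-hydroxy-2,6,6-trimethylcyclohex-2-en-1-one | CC1=CC[C@@H](O)C(C)(C)C1=O | intermediate
9 | (R)-2,6,6-trimethyl-5-[(triethylsilyl)oxy]cyclohex-2-en-1-one | CC1=CC[C@@H](O[Si](CC)(CC)CC)C(C)(C)C1=O | intermediate
10 | lithium (R)-2,6,6-trimethyl-5-[(triethylsilyl)oxy]cyclohex-1-en-1-olate; not isolated | CC1=C([O-])C(C)(C)[C@H](O[Si](CC)(CC)CC)CC1.[Li+] | intermediate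
11 | (R)-2,6,6-trimethyl-5-[(triethylsilyl)oxy]cyclohex-1-en-1-yl trifluoromethanesulfonate | CC1=C(OS(=O)(=O)C(F)(F)F)C(C)(C)[C@H](O[Si](CC)(CC)CC)CC1 | intermediate
12 | methyl (R)-2,6,6-trimethyl-5-[(triethylsilyl)oxy]cyclohex-1-ene-1-carboxylate; not isolated | CC1=C(C(=O)OC)C(C)(C)[C@H](O[Si](CC)(CC)CC)CC1 | intermediate
13 | methyl (R)-5-hydroxy-2,6,6-trimethylcyclohex-1-ene-1-carboxylate | CC1=C(C(=O)OC)C(C)(C)[C@H](O)CC1 | intermediate
14 | methyl (1S,5R)-5-hydroxy-2,6,6-trimethylcyclohex-2-ene-1-carboxylate; not isolated, reacts on as its potassium alkoxide | CC1=CC[C@@H](O)C(C)(C)[C@H]1C(=O)OC | intermediate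
15 | (1S,5R)-2,8,8-trimethyl-6-oxabicyclo[3.2.1]oct-2-en-7-one | CC1=CC[C@H]2OC(=O)[C@@H]1C2(C)C | intermediate
16 | (1R,5S)-5-(hydroxymethyl)-4,6,6-trimethylcyclohex-3-en-1-ol | CC1=CC[C@@H](O)C(C)(C)[C@H]1CO | intermediate
17 | umbelliferone (7-hydroxy-2H-chromen-2-one) | O=c1ccc2ccc(O)cc2o1 | starting material
18 | 7-{[(1S,5R)-5-hydroxy-2,6,6-trimethylcyclohex-2-en-1-yl]methoxy}-2H-chromen-2-one | CC1=CC[C@@H](O)C(C)(C)[C@H]1COc1ccc2ccc(=O)oc2c1 | intermediate
19 | isovaleryl chloride (3-methylbutanoyl chloride) | CC(C)CC(Cl)=O | starting material
20 | (1R,5S)-4,6,6-trimethyl-5-{[(2-oxo-2H-chromen-7-yl)oxy]methyl}cyclohex-3-en-1-yl 3-methylbutanoate | CC1=CC[C@@H](OC(=O)CC(C)C)C(C)(C)[C@H]1COc1ccc2ccc(=O)oc2c1 | target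

## Step count and least certain steps

Total: 11 steps. Longest linear sequence: 11 steps (1 to 20); 17 and 19 enter as purchased materials in steps 10 and 11.

Step 4 (key step; the step bearing the label Proposed new method).
- What may go wrong: poor enantiofacial discrimination or stalled turnover. The α-quaternary aliphatic aldehyde may bind the bulky cationic silicon complex weakly or be held back by reversible chloride addition. The short tether may also impose a transition-state geometry that the chiral pocket does not differentiate.
- Fallback (known chemistry), from 6 back to 8: 6 is cyclised without a chiral promoter by TiCl4 in CH2Cl2 at −78 °C (intramolecular vinylogous Mukaiyama aldol) to racemic 5-hydroxy-2,6,6-trimethylcyclohex-2-en-1-one F1. Lipase-catalysed acylation (Candida antarctica lipase B, vinyl acetate, t-BuOMe) is expected to acetylate one enantiomer, taken here to be the (R)-alcohol. This gives (R)-4,6,6-trimethyl-5-oxocyclohex-3-en-1-yl acetate F2 and leaves (S)-5-hydroxy-2,6,6-trimethylcyclohex-2-en-1-one F3, which is removed by chromatography. The same lipase in pH 7 phosphate buffer then hydrolyses F2 to 8 without an alkoxide being formed. Should the enzyme prefer the (S)-alcohol, the unreacted alcohol is 8 itself.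

Step 2.
- What may go wrong: diversion from C-acylation. N-acylation followed by sigmatropic or ketene pathways, or γ-deprotonation of the unsaturated acid chloride to a vinylketene that adds to the enamine, would consume both partners.
- Fallback, from 1 back to 5: 1 is converted into its silyl enol ether 2-methyl-1-(trimethylsilyloxy)prop-1-ene F4 (Me3SiCl, Et3N, DMF, 80 °C). BF3·OEt2-mediated Mukaiyama aldol addition of F4 to (E)-2-methylbut-2-enal F5 in CH2Cl2 at −78 °C gives racemic (E)-3-hydroxy-2,2,4-trimethylhex-4-enal F6. Its allylic hydroxyl is oxidised with MnO2 in CH2Cl2 to give 5.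

Step 3.
- What may go wrong: premature ring closure promoted by the silyl triflate, which would give racemic silylated aldol, or enolisation with the wrong C1=C2 geometry, which would give material that cannot cyclise.
- Fallback, from 5 back to 6: condensation of 5 with tert-butylamine (MgSO4, CH2Cl2) masks the aldehyde as the non-enolisable aldimine (4E)-1-(tert-butylimino)-2,2,4-trimethylhex-4-en-3-one F7. Kinetic γ-deprotonation with LiN(i-Pr)2 in THF at −78 °C and O-silylation with TBSCl give (3E)-N-tert-butyl-3-[(tert-butyldimethylsilyl)oxy]-2,2,4-trimethylhexa-3,5-dien-1-imine F8, with no silyl triflate present. The aldimine is hydrolysed in a pH 5 acetate buffer at 0 °C to give 6.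

Step 8.
- What may go wrong: slow or misdirected proton removal. The substrate carries an alkoxide and a twisted enoate, so equilibrium γ-deprotonation may be sluggish or may occur at the C2 methyl, moving the alkene out of the ring.
- Fallback, from 12 (isolated by leaving out the acid treatment of step 7) back to 15: irreversible γ-deprotonation of 12 with LiN(i-Pr)2 (THF, −78 °C) and kinetic α-protonation with AcOH at −78 °C give methyl (1S,5R)-2,6,6-trimethyl-5-[(triethylsilyl)oxy]cyclohex-2-ene-1-carboxylate F9 together with its C1 epimer methyl (1R,5R)-2,6,6-trimethyl-5-[(triethylsilyl)oxy]cyclohex-2-ene-1-carboxylate F10. TsOH·H2O in toluene at 60 °C removes the silyl groups; F9 closes to 15, while F10 ends as methyl (1R,5R)-5-hydroxy-2,6,6-trimethylcyclohex-2-ene-1-carboxylate F11, which cannot lactonise. F11 is separated and epimerised at its doubly activated C1–H with KOt-Bu in THF, the cis alkoxide closing to 15.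

Step 10.
- What may go wrong: internal displacement. The activated C7 oxygen may be attacked by the cis C5 hydroxyl, closing a five-membered bridged ether, faster than by the phenoxide at this β-branched carbon.
- Fallback, from 16 back to 20: the primary hydroxyl of 16 is silylated selectively (Et3SiCl 1.0 equiv, imidazole, CH2Cl2, −20 °C) to give (1R,5S)-4,6,6-trimethyl-5-{[(triethylsilyl)oxy]methyl}cyclohex-3-en-1-ol F12. Acylation with 19 (pyridine, 4-(dimethylamino)pyridine) gives (1R,5S)-4,6,6-trimethyl-5-{[(triethylsilyl)oxy]methyl}cyclohex-3-en-1-yl 3-methylbutanoate F13. Pyridinium p-toluenesulfonate in MeOH frees the primary alcohol (1R,5S)-5-(hydroxymethyl)-4,6,6-trimethylcyclohex-3-en-1-yl 3-methylbutanoate F14 under acidic conditions that do not promote acyl migration. Mitsunobu coupling of F14 with 17 (PPh3, diisopropyl azodicarboxylate) then gives 20 with no free C5 hydroxyl present.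

## Further compounds

F1 | step 4 | racemic 5-hydroxy-2,6,6-trimethylcyclohex-2-en-1-one | CC1=CCC(O)C(C)(C)C1=O
F2 | step 4 | (R)-4,6,6-trimethyl-5-oxocyclohex-3-en-1-yl acetate | CC1=CC[C@@H](OC(C)=O)C(C)(C)C1=O
F3 | step 4 | (S)-5-hydroxy-2,6,6-trimethylcyclohex-2-en-1-one | CC1=CC[C@H](O)C(C)(C)C1=O
F4 | step 2 | 2-methyl-1-(trimethylsilyloxy)prop-1-ene | CC(C)=CO[Si](C)(C)C
F5 | step 2 | (E)-2-methylbut-2-enal | C/C=C(\C)C=O
F6 | step 2 | racemic (E)-3-hydroxy-2,2,4-trimethylhex-4-enal | C/C=C(\C)C(O)C(C)(C)C=O
F7 | step 3 | (4E)-1-(tert-butylimino)-2,2,4-trimethylhex-4-en-3-one | C/C=C(\C)C(=O)C(C)(C)/C=N/C(C)(C)C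
F8 | step 3 | (3E)-N-tert-butyl-3-[(tert-butyldimethylsilyl)oxy]-2,2,4-trimethylhexa-3,5-dien-1-imine | C=C/C(C)=C(/O[Si](C)(C)C(C)(C)C)C(C)(C)/C=N/C(C)(C)C
F9 | step 8 | methyl (1S,5R)-2,6,6-trimethyl-5-[(triethylsilyl)oxy]cyclohex-2-ene-1-carboxylate | CC1=CC[C@@H](O[Si](CC)(CC)CC)C(C)(C)[C@H]1C(=O)OC
F10 | step 8 | methyl (1R,5R)-2,6,6-trimethyl-5-[(triethylsilyl)oxy]cyclohex-2-ene-1-carboxylate | CC1=CC[C@@H](O[Si](CC)(CC)CC)C(C)(C)[C@@H]1C(=O)OC
F11 | step 8 | methyl (1R,5R)-5-hydroxy-2,6,6-trimethylcyclohex-2-ene-1-carboxylate | CC1=CC[C@@H](O)C(C)(C)[C@@H]1C(=O)OC
F12 | step 10 | (1R,5S)-4,6,6-trimethyl-5-{[(triethylsilyl)oxy]methyl}cyclohex-3-en-1-ol | CC1=CC[C@@H](O)C(C)(C)[C@H]1CO[Si](CC)(CC)CC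
F13 | step 10 | (1R,5S)-4,6,6-trimethyl-5-{[(triethylsilyl)oxy]methyl}cyclohex-3-en-1-yl 3-methylbutanoate | CC1=CC[C@@H](OC(=O)CC(C)C)C(C)(C)[C@H]1CO[Si](CC)(CC)CC
F14 | step 10 | (1R,5S)-5-(hydroxymethyl)-4,6,6-trimethylcyclohex-3-en-1-yl 3-methylbutanoate | CC1=CC[C@@H](OC(=O)CC(C)C)C(C)(C)[C@H]1CO
A1 | alternative 1 | 2,3-epoxychrysanthenone (2,3-epoxy-2,7,7-trimethylbicyclo[3.1.1]heptan-6-one, epoxide anti to the gem-dimethyl bridge, bridgeheads configured as C1 and C5 of 20) | C[C@]12O[C@H]1C[C@@H](C3=O)C(C)(C)[C@H]23
A2 | alternative 1 | 2,3-epoxy-2,8,8-trimethyl-6-oxabicyclo[3.2.1]octan-7-one (epoxy γ-lactone, carbonyl on C1, ring oxygen on C5, epoxide on the face of the lactone bridge) | C[C@]12O[C@H]1C[C@@H](OC3=O)C(C)(C)[C@H]23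
A3 | alternative 2 | (R)-4-[(tert-butyldimethylsilyl)oxy]-3-methylcyclohex-2-en-1-one | O=C1CC[C@@H](O[Si](C)(C)C(C)(C)C)C(C)=C1
A4 | alternative 2 | cis-(2S,4R)-4-[(tert-butyldimethylsilyl)oxy]-2-(hydroxymethyl)-3,3-dimethylcyclohexan-1-one | O=C1CC[C@@H](O[Si](C)(C)C(C)(C)C)C(C)(C)[C@H]1CO
A5 | alternative 3 | 7-{[(2E)-3-methylpenta-2,4-dien-1-yl]oxy}-2H-chromen-2-one | C=C/C(C)=C/COc1ccc2ccc(=O)oc2c1
A6 | alternative 3 | trans-2,5-dimethyl-1-(2-methylprop-1-en-1-yl)borolane (C2-symmetric, one enantiomer; borolane stereocentres left unspecified in the SMILES of A6 and A7) | CC(C)=CB1C(C)CCC1C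
A7 | alternative 3 | 7-{[5-(trans-2,5-dimethylborolan-1-yl)-2,6,6-trimethylcyclohex-2-en-1-yl]methoxy}-2H-chromen-2-one (C1 arm and C5 boron cis, configured as in 20) | CC1=CC[C@@H](B2C(C)CCC2C)C(C)(C)[C@H]1COc1ccc2ccc(=O)oc2c1
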